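(All runs were computed from invented constants; noise was put on by code.)

Q stands still from 2.00 min on at 10.9 % in Saturday's flask and at 16.7 % in Wednesday's, averaged over the readings of each.

| setting | Saturday's | Wednesday's | flask |
|---|---|---|---|
| E | 0.010 M | 0.010 M | 0.010 M |
| G | 0.010 M | 0.010 M | 0.010 M |
| L | 0.011 M | 0.044 M | 0.0220 M |
| D | 1 mM | 1 mM | 1.0 mM |
| remark | run made earlier | run made earlier |  |
| time |  |  | 40 min |

- Saturday's (time / min: E / %, Q / %): 2.00: 43.1, 9.8; 6.00: 44.2, 11.4; 12.0: 44.8, 11.2; 20.0: 43.8, 10.9; 25.0: 42.9, 10.6; 30.0: 43.8, 11.3
- Wednesday's (time / min: E / %, Q / %): 2.00: 40.5, 17.0; 6.00: 39.8, 16.2; 12.0: 39.8, 17.3; 20.0: 40.9, 16.2; 25.0: 40.3, 17.0; 30.0: 40.3, 16.7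

(each reading ± 0.5 percentage points)

* which holds at 40 min: what has brought the reaction to rest, or that it has not come to rest (no working catalyst is left / all of E has reacted / it is still moving / L has run out first / forward and back rates have come level)
* conversion of E and G together at 40 min
* amount of Q at 40 min, in percent of the E and G together charged
* amount of Q if the flask were left three thousand times as long, in percent of the E and G together charged

- D is single-handed; E and G are mirror images of each other, charged as a racemate, each of them at the stated concentration
- the reaction counts as stopped when no species that holds the E and G together changes by six tenths of a point or more over the second half of the time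

While L stands nearly untouched, Q forms at a rate proportional to L. A D that dies on its own clock therefore gives Q in proportion to the charge of L, a factor of 4.00 between these two flasks. The readings give 1.53, which is less, so the reckoning here takes L to be lost faster the more of it stands.

The simplest such loss runs at b·L·L, beside the use of L for Q at a·L, where a holds D and E, both taken as steady. Compare the two rates at one moment:

Q formed per L lost = a/(b·L)

The comparison drifts in favour of Q as L falls:

dQ = (a/b)·dL/L

So long as b·L stands well above a, equal ratios of L therefore give equal amounts of Q. This defines the gain per doubling, g: the Q added by each doubling of the charge of L, with D and E held. Saturday's and Wednesday's flasks lie 2.00 doublings apart: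

g = (16.7 % − 10.9 %) / 2.00 = 2.9 percentage points

The new flask, with 0.0220 M of L, lies 1.00 doubling above Saturday's:

Q = 10.9 % + 2.9 points = 13.8 %

This reckoning expects the rest to come from the loss of L, and Q to stay there at the long time.

The forecast says no working catalyst is left, with conversion 14 %, Q 14 % and 14 % at the long time: “Dead catalyst means no further change.” Its Q stands close to the one here, and the end it names is another.

The flask gives: L has run out first, with conversion 16.8 %, Q 13.7 %, and 13.7 % at the long time.

    L + D + E → D + Q (k = 2200 M⁻² s⁻¹)
    L + D + G → D + J (k = 450 M⁻² s⁻¹)
    E ⇌ G (k = 0.0120 s⁻¹)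
    2 D → Z (k = 4.60 M⁻¹ s⁻¹)
    2 L → X (k = 9.90 M⁻¹ s⁻¹)

At 4.00 min the flask holds 0.216 % of its charge of L, while D still stands at 31.2 % of its own charge. A neighbouring flask with 0.0055 M of L lies 1.00 doubling below Saturday's, so 2.9 points taken off 10.9 % gives 7.93 % of Q. That neighbouring flask gives 8.20 %.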